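**Retrosynthetic overview**
1. The target comes from its 3'-O-benzyl ether by hydrogenolysis in the last step.
2. The 4-pyranone is the only ring that is built (both benzene rings are bought); it closes by acid cyclodehydration of an o-hydroxyaryl β-diketone.
3. The β-diketone comes from an intermolecular crossed Claisen condensation (key C–C bond, the future C2–C3 of the chromone) between the dianion of 2'-hydroxy-4',5'-dimethoxyacetophenone and ethyl 3-[3-(benzyloxy)-4-methoxyphenyl]propanoate.
4. That ester comes from isovanillin by Wittig two-carbon homologation, alkene hydrogenation and O-benzylation.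
5. Ring order: two purchased arenes, then the pyranone; there is no stereocentre to control.

Assumption: the target has no stereocentre and no stereogenic double bond, so "single enantiomer" is read as the single achiral compound drawn; 2'-hydroxy-4',5'-dimethoxyacetophenone is taken as a catalogue compound.

**Route**

Step 1
Reactants: 1 isovanillin (3-hydroxy-4-methoxybenzaldehyde); 2 ethyl (triphenylphosphoranylidene)acetate
Product: 3 ethyl (E)-3-(3-hydroxy-4-methoxyphenyl)prop-2-enoate
Conditions: 2 (1.2 equiv), toluene, 90 °C, 4 h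
Reagents that add atoms: ethyl (triphenylphosphoranylidene)acetate, CCOC(=O)C=P(c1ccccc1)(c1ccccc1)c1ccccc1
Why: Wittig olefination with a stabilised ylide tolerates the free phenol and gives the (E)-cinnamate, whose geometry is irrelevant because the double bond is saturated in the next step.

Step 2
Reactants: 3 ethyl (E)-3-(3-hydroxy-4-methoxyphenyl)prop-2-enoate
Product: 4 ethyl 3-(3-hydroxy-4-methoxyphenyl)propanoate
Conditions: H2 (1 atm), 10% Pd/C, EtOH, rt, 4 h
Reagents that add atoms: none
Why: Heterogeneous catalytic hydrogenation saturates the conjugated C=C at 1 atm while ester, phenol, aryl ether and arene are inert, and no stereocentre is created.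

Step 3
Reactants: 4 ethyl 3-(3-hydroxy-4-methoxyphenyl)propanoate; 5 benzyl bromide
Product: 6 ethyl 3-[3-(benzyloxy)-4-methoxyphenyl]propanoate
Conditions: BnBr (1.2 equiv), K2CO3 (2 equiv), DMF, 60 °C, 4 h
Reagents that add atoms: benzyl bromide, BrCc1ccccc1
Why: Williamson ether synthesis, in which carbonate deprotonates only the phenol (not the ester α-CH2) and the phenoxide is benzylated by SN2, masking the acidic OH before the enolate chemistry.

Step 4
Reactants: 7 1-(2-hydroxy-4,5-dimethoxyphenyl)ethan-1-one; 6 ethyl 3-[3-(benzyloxy)-4-methoxyphenyl]propanoate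
Product: 9 5-[3-(benzyloxy)-4-methoxyphenyl]-1-(2-hydroxy-4,5-dimethoxyphenyl)pentane-1,3-dione, via disodium phenoxide-enolate dianion 8 (not isolated)
Conditions: 7 (1.2 equiv), NaH (4 equiv), THF, 0 °C → reflux, 1 h; then 6 (1.0 equiv) dropwise, reflux, 3 h; 1 M HCl, 0 °C
Reagents that add atoms: none
Why: Intermolecular crossed Claisen condensation, in which the pre-formed phenoxide–enolate dianion is C-acylated by the ester and irreversible deprotonation of the resulting β-diketone drives the equilibrium, forming the future C2–C3 bond without creating a stereocentre.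

Step 5
Reactants: 9 5-[3-(benzyloxy)-4-methoxyphenyl]-1-(2-hydroxy-4,5-dimethoxyphenyl)pentane-1,3-dione
Product: 11 2-{2-[3-(benzyloxy)-4-methoxyphenyl]ethyl}-6,7-dimethoxy-4H-chromen-4-one, via racemic 2-hydroxychroman-4-one hemiketal 10 (not isolated)
Conditions: conc. HCl (cat.), MeOH, reflux, 2 h
Reagents that add atoms: none
Why: Acid-catalysed cyclodehydration (the ring-closing stage of a Baker–Venkataraman-type chromone synthesis), in which the phenol adds to the distal ketone to give a six-membered hemiketal that loses water to the conjugated 4-pyranone, destroying the transient racemic centre while the aryl benzyl ether survives dilute HCl/MeOH.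

Step 6
Reactants: 11 2-{2-[3-(benzyloxy)-4-methoxyphenyl]ethyl}-6,7-dimethoxy-4H-chromen-4-one
Product: 12 2-[2-(3-hydroxy-4-methoxyphenyl)ethyl]-6,7-dimethoxy-4H-chromen-4-one (target)
Conditions: H2 (1 atm), 10% Pd/C, EtOAc–MeOH (1:1), rt, 2–4 h, stopped when 11 is consumed (TLC)
Reagents that add atoms: none
Why: Catalytic hydrogenolysis of the benzylic C–O bond is fast at 1 atm and room temperature, whereas the vinylogous-ester C2=C3 bond and the ketone of the chromone are reduced only under forcing conditions.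

**Compound list**
1 | isovanillin (3-hydroxy-4-methoxybenzaldehyde) | COc1ccc(C=O)cc1O | starting material
2 | ethyl (triphenylphosphoranylidene)acetate | CCOC(=O)C=P(c1ccccc1)(c1ccccc1)c1ccccc1 | starting material
3 | ethyl (E)-3-(3-hydroxy-4-methoxyphenyl)prop-2-enoate | CCOC(=O)/C=C/c1ccc(OC)c(O)c1 | intermediate
4 | ethyl 3-(3-hydroxy-4-methoxyphenyl)propanoate | CCOC(=O)CCc1ccc(OC)c(O)c1 | intermediate
5 | benzyl bromide | BrCc1ccccc1 | starting material
6 | ethyl 3-[3-(benzyloxy)-4-methoxyphenyl]propanoate | CCOC(=O)CCc1ccc(OC)c(OCc2ccccc2)c1 | intermediate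
7 | 1-(2-hydroxy-4,5-dimethoxyphenyl)ethan-1-one (2'-hydroxy-4',5'-dimethoxyacetophenone) | CC(=O)c1cc(OC)c(OC)cc1O | starting material
8 | disodium 4,5-dimethoxy-2-(1-oxidoethenyl)phenolate (phenoxide-enolate dianion of 7) | [Na+].[Na+].C=C([O-])c1cc(OC)c(OC)cc1[O-] | intermediate (not isolated)
9 | 5-[3-(benzyloxy)-4-methoxyphenyl]-1-(2-hydroxy-4,5-dimethoxyphenyl)pentane-1,3-dione (diketo form drawn; largely enolised) | COc1ccc(CCC(=O)CC(=O)c2cc(OC)c(OC)cc2O)cc1OCc1ccccc1 | intermediate
10 | rac-2-{2-[3-(benzyloxy)-4-methoxyphenyl]ethyl}-2-hydroxy-6,7-dimethoxychroman-4-one (racemic hemiketal) | COc1ccc(CCC2(O)CC(=O)c3cc(OC)c(OC)cc3O2)cc1OCc1ccccc1 | intermediate (not isolated)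
11 | 2-{2-[3-(benzyloxy)-4-methoxyphenyl]ethyl}-6,7-dimethoxy-4H-chromen-4-one | COc1ccc(CCc2cc(=O)c3cc(OC)c(OC)cc3o2)cc1OCc1ccccc1 | intermediate
12 | 2-[2-(3-hydroxy-4-methoxyphenyl)ethyl]-6,7-dimethoxy-4H-chromen-4-one (achiral) | COc1ccc(CCc2cc(=O)c3cc(OC)c(OC)cc3o2)cc1O | target

**Summary**
Total step count: 6. Longest linear sequence: 6 steps (1 → 3 → 4 → 6 → 9 → 11 → 12); ketone 7 enters at step 4.

**Steps most likely to fail, with fallbacks**

Step 4 (crossed Claisen). The risks are self-condensation of ester 6, O-acylation of the phenoxide and incomplete conversion. The fallback replaces the intermolecular enolate acylation by an intramolecular acyl transfer (Baker–Venkataraman rearrangement). Setting out from 6, saponify (LiOH, THF–H2O, rt; then HCl) to 3-[3-(benzyloxy)-4-methoxyphenyl]propanoic acid F1. Esterify the phenol of 7 with it (DCC, DMAP, CH2Cl2, rt) to give 2-acetyl-4,5-dimethoxyphenyl 3-[3-(benzyloxy)-4-methoxyphenyl]propanoate F2. Treat F2 with KOtBu (THF, 0 °C → rt) so that the ketone enolate attacks the neighbouring aryl ester; acidic work-up comes back to the route at diketone 9.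

Step 6 (hydrogenolysis). The risk is over-reduction of the chromone C2=C3 bond or ketone (chromanone or chromanol by-products). The fallback avoids a reductive deprotection by carrying an acid-labile group instead of benzyl. Setting out from 4, protect with MOMCl and iPr2NEt (CH2Cl2, 0 °C → rt) to give ethyl 3-[4-methoxy-3-(methoxymethoxy)phenyl]propanoate F3. Condense F3 with 7 under the step-4 conditions (NaH, THF, reflux, through dianion 8) to 1-(2-hydroxy-4,5-dimethoxyphenyl)-5-[4-methoxy-3-(methoxymethoxy)phenyl]pentane-1,3-dione F4. Heating F4 in HCl/MeOH closes the ring through rac-2-hydroxy-6,7-dimethoxy-2-{2-[4-methoxy-3-(methoxymethoxy)phenyl]ethyl}chroman-4-one F5 to 6,7-dimethoxy-2-{2-[4-methoxy-3-(methoxymethoxy)phenyl]ethyl}-4H-chromen-4-one F6. Neither is isolated, and the MOM acetal of F6 is cleaved in the same pot, so the fallback comes back at target 12.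

Step 5 (cyclodehydration). The risks are stalling at hemiketal 10 and partial loss of the benzyl ether if the acid has to be made stronger. The fallback reverses the order of the last two operations. Setting out from 9, hydrogenolyse first (H2 1 atm, Pd/C, EtOAc, rt; no chromone C=C is present yet) to 1-(2-hydroxy-4,5-dimethoxyphenyl)-5-(3-hydroxy-4-methoxyphenyl)pentane-1,3-dione F7. Then cyclise with nothing left to protect (cat. H2SO4, AcOH, 100 °C), through rac-2-hydroxy-2-[2-(3-hydroxy-4-methoxyphenyl)ethyl]-6,7-dimethoxychroman-4-one F8 (not isolated), which comes back to the route at target 12.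

**Further compounds**
F1 | step 4 | 3-[3-(benzyloxy)-4-methoxyphenyl]propanoic acid | OC(=O)CCc1ccc(OC)c(OCc2ccccc2)c1
F2 | step 4 | 2-acetyl-4,5-dimethoxyphenyl 3-[3-(benzyloxy)-4-methoxyphenyl]propanoate | CC(=O)c1cc(OC)c(OC)cc1OC(=O)CCc1ccc(OC)c(OCc2ccccc2)c1
F3 | step 6 | ethyl 3-[4-methoxy-3-(methoxymethoxy)phenyl]propanoate | CCOC(=O)CCc1ccc(OC)c(OCOC)c1
F4 | step 6 | 1-(2-hydroxy-4,5-dimethoxyphenyl)-5-[4-methoxy-3-(methoxymethoxy)phenyl]pentane-1,3-dione | COCOc1cc(CCC(=O)CC(=O)c2cc(OC)c(OC)cc2O)ccc1OC
F5 | step 6 | rac-2-hydroxy-6,7-dimethoxy-2-{2-[4-methoxy-3-(methoxymethoxy)phenyl]ethyl}chroman-4-one | COCOc1cc(CCC2(O)CC(=O)c3cc(OC)c(OC)cc3O2)ccc1OC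
F6 | step 6 | 6,7-dimethoxy-2-{2-[4-methoxy-3-(methoxymethoxy)phenyl]ethyl}-4H-chromen-4-one | COCOc1cc(CCc2cc(=O)c3cc(OC)c(OC)cc3o2)ccc1OC
F7 | step 5 | 1-(2-hydroxy-4,5-dimethoxyphenyl)-5-(3-hydroxy-4-methoxyphenyl)pentane-1,3-dione | COc1ccc(CCC(=O)CC(=O)c2cc(OC)c(OC)cc2O)cc1O
F8 | step 5 | rac-2-hydroxy-2-[2-(3-hydroxy-4-methoxyphenyl)ethyl]-6,7-dimethoxychroman-4-one | COc1ccc(CCC2(O)CC(=O)c3cc(OC)c(OC)cc3O2)cc1O
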